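**Plan** (prostanoid numbering: C1 = ester carbon, C9 = ring ketone, ring = C8–C12)

- Retrosynthesis: remove the C12 silyl ether and the C7 acetate, cut C7–C8 (aldol), then cut the cyclopentenone across both C10=C11 and C8–C12 into a three-carbon and a two-carbon piece, and cut the latter at C12–C13.
- Enabling feature: the ring is a 2-bromo-4-hydroxycyclopent-2-enone. C8–C9(=O)–C10(Br) is 1,3-dibromoacetone with one bromine left in place, and C11–C12 is an α-oxygenated aldehyde (C11 at the aldehyde level, C12 the carbinol). An enamine of that aldehyde can therefore join the dibromide by C-alkylation, Mannich closure and loss of the amine in one flask.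
- Forward: glycolate alkylation builds C11–C20; the five-membered ring (the only ring) arises in the annulation; the C1–C7 chain is joined by an aldol reaction, followed by acetylation and desilylation.
- Stereochemistry: C12 from the L-proline-derived amine that is expelled in the annulation; C8 and C7 from the substrate-controlled anti aldol; the two Z alkenes from (2Z)-oct-2-en-1-ol and a Lindlar reduction.

Key step: step 6

Remark: 6 and 7 are carried as racemates, because their stereocentre becomes trigonal in enamine 9.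

Step 1
Reactants: 1 (2Z)-oct-2-en-1-ol
Product: 2 (2Z)-1-bromooct-2-ene
Conditions: CBr4, PPh3, CH2Cl2, 0 °C
Reagents that add atoms: tetrabromomethane, BrC(Br)(Br)Br
Why: Appel bromination by SN2 at the primary allylic carbon should leave the Z alkene untouched.

Step 2
Reactants: 3 ethyl glycolate
Product: 4 ethyl 2-[(triethylsilyl)oxy]acetate
Conditions: Et3SiCl, imidazole, CH2Cl2, 0 °C to rt
Reagents that add atoms: chlorotriethylsilane, CC[Si](Cl)(CC)CC
Why: Standard silylation of a primary alcohol; the triethylsilyl group is chosen because it survives enolate chemistry and can later be removed from a tertiary oxygen under mild acid.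

Step 3
Reactants: 4 ethyl 2-[(triethylsilyl)oxy]acetate; 2 (2Z)-1-bromooct-2-ene
Product: 6 ethyl (4Z)-2-[(triethylsilyl)oxy]dec-4-enoate (racemic), via lithium enolate 5 (not isolated)
Conditions: LiN(iPr)2 (1.05 equiv), THF, −78 °C; then 2, DMPU, −78 to −40 °C
Reagents that add atoms: none
Why: C-alkylation of an α-silyloxy ester enolate by a primary allylic bromide (SN2) should form C12–C13; the new stereocentre is racemic and is erased in step 5.

Step 4
Reactants: 6 ethyl (4Z)-2-[(triethylsilyl)oxy]dec-4-enoate (racemic)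
Product: 7 (4Z)-2-[(triethylsilyl)oxy]dec-4-enal (racemic)
Conditions: iBu2AlH (1.1 equiv), CH2Cl2, −78 °C; MeOH, then aq. potassium sodium tartrate (KNaC4H4O6)
Reagents that add atoms: none
Why: Partial reduction of an α-silyloxy ester should stop at the aldehyde, because the aluminium hemiacetal is stable at −78 °C.

Step 5
Reactants: 7 (4Z)-2-[(triethylsilyl)oxy]dec-4-enal (racemic); 8 (2S)-2-(diphenylmethyl)pyrrolidine
Product: 9 (2S)-2-(diphenylmethyl)-1-[(1Z,4Z)-2-[(triethylsilyl)oxy]deca-1,4-dien-1-yl]pyrrolidine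
Conditions: toluene, 4 Å molecular sieves, rt; filtered and concentrated under argon
Reagents that add atoms: none
Why: Condensation of an α-branched aldehyde with a secondary amine should give the enamine, expected mainly as the Z isomer (silyloxy oxygen cis to nitrogen) in the s-trans rotamer, because A(1,3) strain places the smaller group next to the pyrrolidine.

Step 6
Reactants: 9 (2S)-2-(diphenylmethyl)-1-[(1Z,4Z)-2-[(triethylsilyl)oxy]deca-1,4-dien-1-yl]pyrrolidine; 10 1,3-dibromoacetone
Product: 13 (4S)-2-bromo-4-[(2Z)-oct-2-en-1-yl]-4-[(triethylsilyl)oxy]cyclopent-2-en-1-one, via iminium bromide 11 (not isolated), via Mannich base hydrobromide 12 (not isolated)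
Conditions: 10 (1.05 equiv), MeCN, 4 Å molecular sieves, −20 °C to rt; then AcOH/NaOAc (0.2 equiv each), 45 °C
Reagents that add atoms: none
Why: Proposed new method: the enamine carbon that becomes C12 displaces one bromide of 10 (Stork-type C-alkylation, C8–C12), the iminium 11 so formed has no α-hydrogen and is captured by the enol of its own bromomethyl ketone (intramolecular Mannich reaction, C10–C11), and the β-ammonium ketone 12 loses the amine by E1cB so that C10=C11 appears with the bromine still on C10. The closest known reaction types are the Stork alkylation of aldehyde enamines by α-halo ketones followed by aldol condensation of the 4-oxo aldehyde, the Noyori [3+2] cyclopentenone annulation of enamines with oxyallyl species from α,α'-dibromo ketones, and the Robinson-type annulation of proline-derived enamines of α-branched aldehydes. The five-membered ring closes by a 5-(enolendo)-exo-trig Mannich cyclization, the mode by which 1,4-dicarbonyl compounds give cyclopentenones. C12 is the only stereocentre that is kept: in the Z, s-trans enamine the diphenylmethyl group lies under the Re face of that carbon, so the dibromide should enter on the Si face and give the 4S ring carbon, while the centres at C10 and C11 of 12 are erased in the elimination. The step needs C- over N-alkylation (N-alkylation by an α-halo ketone is reversible, C-alkylation is not), reaction at C12 and not C11 (the nitrogen is the stronger donor), a single substitution on 10 (the quaternary iminium cannot act as a nucleophile again), and loss of the amine instead of aziridinium formation by displacement of the neighbouring bromide (the buffer keeps the amine protonated and the quaternary neighbour speeds the retro-Michael step).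

Step 7
Reactants: 14 hex-5-ynoic acid
Product: 16 7-hydroxyhept-5-ynoic acid, via dilithium salt 15 (not isolated)
Conditions: n-BuLi (2.2 equiv), THF, −78 to 0 °C; (CH2O)n, 0 °C to rt; then 1 M HCl
Reagents that add atoms: paraformaldehyde (formaldehyde), C=O
Why: The carboxylate/acetylide dianion should add to formaldehyde only at the acetylide carbon (hydroxymethylation of a terminal alkyne).

Step 8
Reactants: 16 7-hydroxyhept-5-ynoic acid
Product: 17 methyl 7-hydroxyhept-5-ynoate
Conditions: MeOH, H2SO4 (cat.), rt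
Reagents that add atoms: methanol, CO
Why: Fischer esterification; the propargylic alcohol is inert under these conditions.

Step 9
Reactants: 17 methyl 7-hydroxyhept-5-ynoate
Product: 18 methyl (5Z)-7-hydroxyhept-5-enoate
Conditions: H2 (1 atm), Lindlar catalyst (Pd on CaCO3 poisoned with Pb(OAc)2), quinoline, EtOAc, rt
Reagents that add atoms: none
Why: Lindlar semi-hydrogenation adds hydrogen syn and should give the Z alkene (C5=C6).

Step 10
Reactants: 18 methyl (5Z)-7-hydroxyhept-5-enoate
Product: 19 methyl (5Z)-7-oxohept-5-enoate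
Conditions: Dess–Martin periodinane, NaHCO3, CH2Cl2, 0 °C; used at once
Reagents that add atoms: none
Why: Buffered Dess–Martin oxidation of an allylic alcohol is mild enough that the Z enal should be obtained without isomerization if it is used immediately.

Step 11
Reactants: 13 (4S)-2-bromo-4-[(2Z)-oct-2-en-1-yl]-4-[(triethylsilyl)oxy]cyclopent-2-en-1-one; 19 methyl (5Z)-7-oxohept-5-enoate
Product: 21 methyl (5Z,7S)-7-[(1R,5S)-3-bromo-5-[(2Z)-oct-2-en-1-yl]-2-oxo-5-[(triethylsilyl)oxy]cyclopent-3-en-1-yl]-7-hydroxyhept-5-enoate, via lithium dienolate 20 (not isolated)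
Conditions: LiN(iPr)2 (1.0 equiv), THF, −78 °C; then 19, −78 °C; AcOH quench at −78 °C
Reagents that add atoms: none
Why: Kinetic lithium aldol of the cross-conjugated dienolate, which can form only at C8, through a Zimmerman–Traxler chair: the ring-locked E enolate should give the 7,8-anti adduct and the aldehyde should approach C8 anti to the octenyl CH2 on C12 (syn to the smaller silyloxy oxygen), setting C8 as R and C7 as S.

Step 12
Reactants: 21 methyl (5Z,7S)-7-[(1R,5S)-3-bromo-5-[(2Z)-oct-2-en-1-yl]-2-oxo-5-[(triethylsilyl)oxy]cyclopent-3-en-1-yl]-7-hydroxyhept-5-enoate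
Product: 22 methyl (5Z,7S)-7-acetoxy-7-[(1R,5S)-3-bromo-5-[(2Z)-oct-2-en-1-yl]-2-oxo-5-[(triethylsilyl)oxy]cyclopent-3-en-1-yl]hept-5-enoate
Conditions: Ac2O, pyridine, CH2Cl2, 0 °C (no DMAP)
Reagents that add atoms: acetic anhydride, CC(=O)OC(C)=O
Why: Acetylation of the secondary allylic alcohol with a weak base at low temperature should avoid E1cB loss of the new β-acetoxy group and leaves C7 and C8 untouched.

Step 13
Reactants: 22 methyl (5Z,7S)-7-acetoxy-7-[(1R,5S)-3-bromo-5-[(2Z)-oct-2-en-1-yl]-2-oxo-5-[(triethylsilyl)oxy]cyclopent-3-en-1-yl]hept-5-enoate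
Product: 23 methyl (5Z,7S)-7-acetoxy-7-[(1R,5S)-3-bromo-5-hydroxy-5-[(2Z)-oct-2-en-1-yl]-2-oxocyclopent-3-en-1-yl]hept-5-enoate
Conditions: HF·pyridine, pyridine, THF, 0 °C to rt
Reagents that add atoms: none
Why: Buffered HF should cleave the tertiary triethylsilyl ether under mildly acidic conditions that spare the β-acetoxy ketone, the vinyl bromide, the methyl ester and both Z alkenes.

**Compound list**

1 | (2Z)-oct-2-en-1-ol | CCCCC/C=C\CO | starting material
2 | (2Z)-1-bromooct-2-ene | CCCCC/C=C\CBr | intermediate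
3 | ethyl glycolate (ethyl 2-hydroxyacetate) | CCOC(=O)CO | starting material
4 | ethyl 2-[(triethylsilyl)oxy]acetate | CCOC(=O)CO[Si](CC)(CC)CC | intermediate
5 | lithium enolate of 4 | CCOC(O[Li])=CO[Si](CC)(CC)CC | intermediate
6 | ethyl (4Z)-2-[(triethylsilyl)oxy]dec-4-enoate (racemic) | CCCCC/C=C\CC(O[Si](CC)(CC)CC)C(=O)OCC | intermediate
7 | (4Z)-2-[(triethylsilyl)oxy]dec-4-enal (racemic) | CCCCC/C=C\CC(O[Si](CC)(CC)CC)C=O | intermediate
8 | (2S)-2-(diphenylmethyl)pyrrolidine | C(c1ccccc1)(c2ccccc2)[C@@H]3CCCN3 | starting material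
9 | (2S)-2-(diphenylmethyl)-1-[(1Z,4Z)-2-[(triethylsilyl)oxy]deca-1,4-dien-1-yl]pyrrolidine | CCCCC/C=C\C/C(O[Si](CC)(CC)CC)=C/N1CCC[C@H]1C(c2ccccc2)c3ccccc3 | intermediate
10 | 1,3-dibromoacetone (1,3-dibromopropan-2-one) | BrCC(=O)CBr | starting material
11 | (2S)-1-[(2S)-5-bromo-2-[(2Z)-oct-2-en-1-yl]-4-oxo-2-[(triethylsilyl)oxy]pentylidene]-2-(diphenylmethyl)pyrrolidin-1-ium bromide | CCCCC/C=C\C[C@](O[Si](CC)(CC)CC)(CC(=O)CBr)C=[N+]1CCC[C@H]1C(c2ccccc2)c3ccccc3.[Br-] | intermediate
12 | (4S)-2-bromo-3-[(2S)-2-(diphenylmethyl)pyrrolidin-1-yl]-4-[(2Z)-oct-2-en-1-yl]-4-[(triethylsilyl)oxy]cyclopentan-1-one hydrobromide (epimers at C2 and C3) | CCCCC/C=C\C[C@@]1(O[Si](CC)(CC)CC)C(N2CCC[C@H]2C(c3ccccc3)c4ccccc4)C(Br)C(=O)C1.Br | intermediate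
13 | (4S)-2-bromo-4-[(2Z)-oct-2-en-1-yl]-4-[(triethylsilyl)oxy]cyclopent-2-en-1-one | CCCCC/C=C\C[C@@]1(O[Si](CC)(CC)CC)C=C(Br)C(=O)C1 | intermediate
14 | hex-5-ynoic acid | OC(=O)CCCC#C | starting material
15 | dilithium salt of 14 (carboxylate and acetylide) | [Li]OC(=O)CCCC#C[Li] | intermediate
16 | 7-hydroxyhept-5-ynoic acid | OC(=O)CCCC#CCO | intermediate
17 | methyl 7-hydroxyhept-5-ynoate | COC(=O)CCCC#CCO | intermediate
18 | methyl (5Z)-7-hydroxyhept-5-enoate | COC(=O)CCC/C=C\CO | intermediate
19 | methyl (5Z)-7-oxohept-5-enoate | COC(=O)CCC/C=C\C=O | intermediate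
20 | lithium dienolate of 13 (enolized toward C8) | CCCCC/C=C\C[C@@]1(O[Si](CC)(CC)CC)C=C(Br)C(O[Li])=C1 | intermediate
21 | methyl (5Z,7S)-7-[(1R,5S)-3-bromo-5-[(2Z)-oct-2-en-1-yl]-2-oxo-5-[(triethylsilyl)oxy]cyclopent-3-en-1-yl]-7-hydroxyhept-5-enoate | CCCCC/C=C\C[C@@]1(O[Si](CC)(CC)CC)C=C(Br)C(=O)[C@@H]1[C@H](/C=C\CCCC(=O)OC)O | intermediate
22 | methyl (5Z,7S)-7-acetoxy-7-[(1R,5S)-3-bromo-5-[(2Z)-oct-2-en-1-yl]-2-oxo-5-[(triethylsilyl)oxy]cyclopent-3-en-1-yl]hept-5-enoate | CCCCC/C=C\C[C@@]1(O[Si](CC)(CC)CC)C=C(Br)C(=O)[C@@H]1[C@H](/C=C\CCCC(=O)OC)OC(C)=O | intermediate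
23 | methyl (5Z,7S)-7-acetoxy-7-[(1R,5S)-3-bromo-5-hydroxy-5-[(2Z)-oct-2-en-1-yl]-2-oxocyclopent-3-en-1-yl]hept-5-enoate | CCCCC/C=C\C[C@@]1(O)C=C(Br)C(=O)[C@@H]1[C@H](/C=C\CCCC(=O)OC)OC(C)=O | target

**Step count and risks**

Total steps: 13. Longest linear sequence: 8 steps (1, 3, 4, 5, 6, 11, 12, 13).

Steps most likely to fail:

1. Step 6 (carries the label). What may go wrong: the two faces of the enamine carbon may not be told apart well enough, N-alkylation may win over C-alkylation, or the Mannich closure and loss of the amine may stall. The fallback uses known chemistry, takes C12 from the chiral pool, sets out from bromide 2 and returns at 13. (S)-Malic acid F1 is condensed with pivalaldehyde (TsOH, pentane, azeotropic removal of water) to the cis dioxolanone (2S,4S)-2-tert-butyl-5-oxo-1,3-dioxolane-4-acetic acid F2. Its dianion (LiN(SiMe3)2, THF, −78 °C) is alkylated by 2 anti to the tert-butyl group (self-regeneration of the stereocentre), giving 2-[(2S,4S)-2-tert-butyl-4-[(2Z)-oct-2-en-1-yl]-5-oxo-1,3-dioxolan-4-yl]acetic acid F3, whose quaternary carbon already has the configuration of C12. iBu2AlH (−78 °C) reduces only the dioxolanone carbonyl, and the lactol closes onto the free acid (TsOH cat.) to the cis-fused lactone acetal 2-tert-butyl-6a-[(2Z)-oct-2-en-1-yl]tetrahydrofuro[2,3-d][1,3]dioxol-5-one F4. Bromomethyllithium made in situ (CH2Br2, n-BuLi, THF, −78 °C) opens the lactone to the bromomethyl ketone; on work-up the freed hemiacetal loses pivalaldehyde to give (2S)-5-bromo-2-hydroxy-2-[(2Z)-oct-2-en-1-yl]-4-oxopentanal F5. Pyrrolidinium acetate closes F5 by aldol condensation to (4S)-2-bromo-4-hydroxy-4-[(2Z)-oct-2-en-1-yl]cyclopent-2-en-1-one F6, and Et3SiOTf/2,6-lutidine gives 13.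

2. Step 11. What may go wrong: the Z enal may isomerize under the basic conditions, and the lithium aldol may show weak syn/anti or facial discrimination. The fallback sets out from 13 and 17 and returns at 22; it uses a boron enolate and an alkyne as a latent Z alkene. Alcohol 17 is oxidized (Dess–Martin periodinane) to methyl 7-oxohept-5-ynoate F7, which cannot isomerize. The dicyclohexylboron enolate of 13 ((c-C6H11)2BCl, Et3N, −78 °C) reacts with F7 through a tight chair to the anti adduct methyl (7R)-7-[(1R,5S)-3-bromo-5-[(2Z)-oct-2-en-1-yl]-2-oxo-5-[(triethylsilyl)oxy]cyclopent-3-en-1-yl]-7-hydroxyhept-5-ynoate F8 (same spatial arrangement as 21; the descriptor changes with the alkyne). Acetylation (Ac2O, pyridine) gives the propargylic acetate methyl (7R)-7-acetoxy-7-[(1R,5S)-3-bromo-5-[(2Z)-oct-2-en-1-yl]-2-oxo-5-[(triethylsilyl)oxy]cyclopent-3-en-1-yl]hept-5-ynoate F9, and Lindlar semi-hydrogenation (Pd on CaCO3 poisoned with Pb(OAc)2, quinoline) gives 22.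

3. Step 3. What may go wrong: 1,2-silyl migration from oxygen to carbon or self-condensation of the glycolate enolate may compete with C-alkylation. The fallback forms C11–C12 by cyanide addition instead of forming C12–C13 by alkylation; it sets out from commercial (3Z)-non-3-en-1-ol F10 and returns at 7. Oxidation (Dess–Martin periodinane, NaHCO3) gives (3Z)-non-3-enal F11. Et3SiCN with ZnI2 (cat.) gives the silylated cyanohydrin (4Z)-2-[(triethylsilyl)oxy]dec-4-enenitrile F12 (racemic). iBu2AlH (−78 °C) followed by mild aqueous acid gives aldehyde 7.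

**Further compounds**

F1 | step 6 | (S)-malic acid | O[C@@H](CC(=O)O)C(=O)O
F2 | step 6 | (2S,4S)-2-tert-butyl-5-oxo-1,3-dioxolane-4-acetic acid | OC(=O)C[C@@H]1O[C@H](C(C)(C)C)OC1=O
F3 | step 6 | 2-[(2S,4S)-2-tert-butyl-4-[(2Z)-oct-2-en-1-yl]-5-oxo-1,3-dioxolan-4-yl]acetic acid | OC(=O)C[C@]1(C/C=C\CCCCC)O[C@H](C(C)(C)C)OC1=O
F4 | step 6 | cis-fused lactone acetal 2-tert-butyl-6a-[(2Z)-oct-2-en-1-yl]tetrahydrofuro[2,3-d][1,3]dioxol-5-one (quaternary carbon and acetal carbon as in F3) | CCCCC/C=C\C[C@]12CC(=O)O[C@H]1O[C@@H](C(C)(C)C)O2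
F5 | step 6 | (2S)-5-bromo-2-hydroxy-2-[(2Z)-oct-2-en-1-yl]-4-oxopentanal | CCCCC/C=C\C[C@@](O)(C=O)CC(=O)CBr
F6 | step 6 | (4S)-2-bromo-4-hydroxy-4-[(2Z)-oct-2-en-1-yl]cyclopent-2-en-1-one | CCCCC/C=C\C[C@@]1(O)C=C(Br)C(=O)C1
F7 | step 11 | methyl 7-oxohept-5-ynoate | COC(=O)CCCC#CC=O
F8 | step 11 | methyl (7R)-7-[(1R,5S)-3-bromo-5-[(2Z)-oct-2-en-1-yl]-2-oxo-5-[(triethylsilyl)oxy]cyclopent-3-en-1-yl]-7-hydroxyhept-5-ynoate | CCCCC/C=C\C[C@@]1(O[Si](CC)(CC)CC)C=C(Br)C(=O)[C@@H]1[C@H](C#CCCCC(=O)OC)O
F9 | step 11 | methyl (7R)-7-acetoxy-7-[(1R,5S)-3-bromo-5-[(2Z)-oct-2-en-1-yl]-2-oxo-5-[(triethylsilyl)oxy]cyclopent-3-en-1-yl]hept-5-ynoate | CCCCC/C=C\C[C@@]1(O[Si](CC)(CC)CC)C=C(Br)C(=O)[C@@H]1[C@H](C#CCCCC(=O)OC)OC(C)=O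
F10 | step 3 | (3Z)-non-3-en-1-ol | CCCCC/C=C\CCO
F11 | step 3 | (3Z)-non-3-enal | CCCCC/C=C\CC=O
F12 | step 3 | (4Z)-2-[(triethylsilyl)oxy]dec-4-enenitrile (racemic) | CCCCC/C=C\CC(O[Si](CC)(CC)CC)C#N
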